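**Plan**

- Retrosynthesis, in order: the two benzyl ethers; the C4 carbonyl (quinone back to the 1‑naphthol); the ring B bond C6–C7; the C6–CH2 bond to the vanillyl group; the alkyne carbon C6 (C5 is a formyl carbon); the C8–C8a bond.
- Enabling feature: ring B of the naphthoquinone (C4a, C5, C6, C7, C8, C8a) carries benzyl on C6, methyl on C7 and aryl on C8. Opening C6–C7 leaves ring A with a C5≡C6 alkyne on C4a and a 1‑arylpropenyl group (C8=C7) on C8a, and attack of C7 on C6 puts the positive charge on C8, where the aryl group and ring A stabilize it.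
- Forward: ring A is bought as 2‑bromoisovanillin. A Suzuki coupling attaches C8=C7 at C8a, Ohira–Bestmann homologation makes C5≡C6–H, and copper‑catalysed benzylation completes the enyne.
- Monovalent gold then closes ring B, the only ring formed. Acid frees the C1 naphthol, K2NO(SO3)2 installs the C4 carbonyl, and hydrogenolysis followed by air releases the two phenols.
- Stereochemistry: the target has no stereocentre, and the propenyl geometry of the precursor is erased when ring B aromatizes.

Key step: step 9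

Remark: the Z geometry written for 8, 10, 13 and 14 is what the stereoretentive sequence of steps 2, 3 and 5 should deliver; any E isomer would converge in step 9. [4‑(Benzyloxy)‑3‑methoxyphenyl]methanol and the Ohira–Bestmann reagent are taken as commercial.

**Route**

Step 1
Reactants: 1 propiovanillone
Product: 2 1‑[4‑(benzyloxy)‑3‑methoxyphenyl]propan‑1‑one
Conditions: BnBr, K2CO3, acetone, reflux
Reagents that add atoms: benzyl bromide, BrCc1ccccc1
Why: Williamson etherification of the acidic para‑acyl phenol, which K2CO3 deprotonates while leaving the ketone α‑CH2 untouched.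

Step 2
Reactants: 2 1‑[4‑(benzyloxy)‑3‑methoxyphenyl]propan‑1‑one
Product: 4 (Z)‑1‑[4‑(benzyloxy)‑3‑methoxyphenyl]prop‑1‑en‑1‑yl trifluoromethanesulfonate, via potassium Z‑enolate 3 (not isolated)
Conditions: KN(SiMe3)2, THF, −78 °C; then PhNTf2, −78 °C to rt
Reagents that add atoms: N‑phenylbis(trifluoromethanesulfonimide), O=S(=O)(N(c1ccccc1)S(=O)(=O)C(F)(F)F)C(F)(F)F
Why: Kinetic enolization of an aryl ethyl ketone should give the Z enolate (allylic strain keeps the methyl away from the aryl group), and O‑sulfonylation with PhNTf2 is the standard enol triflate synthesis.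

Step 3
Reactants: 4 (Z)‑enol triflate
Product: 5 (E)‑2‑{1‑[4‑(benzyloxy)‑3‑methoxyphenyl]prop‑1‑en‑1‑yl}‑4,4,5,5‑tetramethyl‑1,3,2‑dioxaborolane (boron cis to methyl)
Conditions: B2pin2, PdCl2(PPh3)2 (3 mol %), PPh3, KOPh, toluene, 50 °C
Reagents that add atoms: bis(pinacolato)diboron, CC1(C)OB(OC1(C)C)B1OC(C)(C)C(C)(C)O1
Why: Miyaura borylation of an alkenyl triflate proceeds with retention of geometry, and the weak base KOPh activates the diboron without promoting Suzuki coupling of product with unreacted triflate.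

Step 4
Reactants: 6 2‑bromoisovanillin
Product: 7 2‑bromo‑4‑methoxy‑3‑(methoxymethoxy)benzaldehyde
Conditions: MOMCl, iPr2NEt, CH2Cl2, 0 °C to rt
Reagents that add atoms: chloromethyl methyl ether, COCCl
Why: O‑alkylation of the phenol gives a MOM acetal that tolerates the basic, organometallic and palladium steps ahead and is later removed by acid without touching the benzyl ethers.

Step 5
Reactants: 7 2‑bromo‑4‑methoxy‑3‑(methoxymethoxy)benzaldehyde; 5 alkenyl pinacol boronate
Product: 8 (Z)‑2‑{1‑[4‑(benzyloxy)‑3‑methoxyphenyl]prop‑1‑en‑1‑yl}‑4‑methoxy‑3‑(methoxymethoxy)benzaldehyde (methyl cis to ring A)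
Conditions: Pd(OAc)2 (5 mol %), SPhos (10 mol %), K3PO4, toluene/H2O, 90 °C
Reagents that add atoms: none
Why: Suzuki–Miyaura coupling in which the ortho‑formyl group accelerates oxidative addition of the C–Br bond to zerovalent palladium, the bulky electron‑rich biaryl phosphine handles the doubly ortho‑flanked bromide, and the alkenyl boronate transfers with retention.

Step 6
Reactants: 8 diarylpropene aldehyde; 9 dimethyl (1‑diazo‑2‑oxopropyl)phosphonate
Product: 10 (Z)‑2‑{1‑[4‑(benzyloxy)‑3‑methoxyphenyl]prop‑1‑en‑1‑yl}‑1‑ethynyl‑4‑methoxy‑3‑(methoxymethoxy)benzene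
Conditions: 9, K2CO3, MeOH/THF, 0 °C to rt
Reagents that add atoms: dimethyl (1‑diazo‑2‑oxopropyl)phosphonate 9, COP(=O)(OC)C(=[N+]=[N-])C(C)=O
Why: Ohira–Bestmann variant of the Seyferth–Gilbert homologation, in which methanolysis releases the diazomethylphosphonate anion, olefination of the non‑enolizable aldehyde gives a diazoalkene, and loss of N2 with 1,2‑hydride shift gives the terminal alkyne under conditions that spare the MOM and benzyl ethers.

Step 7
Reactants: 11 [4‑(benzyloxy)‑3‑methoxyphenyl]methanol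
Product: 12 1‑(benzyloxy)‑4‑(bromomethyl)‑2‑methoxybenzene
Conditions: PBr3, Et2O, 0 °C; used at once
Reagents that add atoms: phosphorus tribromide, BrP(Br)Br
Why: Primary benzylic alcohols are converted cleanly into bromides by PBr3 through the phosphite ester, and the labile electron‑rich bromide is taken forward without storage.

Step 8
Reactants: 10 terminal alkyne; 12 1‑(benzyloxy)‑4‑(bromomethyl)‑2‑methoxybenzene
Product: 14 (Z)‑1‑{3‑[4‑(benzyloxy)‑3‑methoxyphenyl]prop‑1‑yn‑1‑yl}‑2‑{1‑[4‑(benzyloxy)‑3‑methoxyphenyl]prop‑1‑en‑1‑yl}‑4‑methoxy‑3‑(methoxymethoxy)benzene, via alkynylmagnesium bromide 13 (not isolated)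
Conditions: EtMgBr, THF, 0 °C to rt; then CuBr·SMe2 (10 mol %), 12, THF, 50 °C
Reagents that add atoms: none
Why: Copper‑catalysed substitution of a benzylic bromide by an alkynyl Grignard reagent is the classical C(sp)–C(sp3) route to 1,3‑diarylpropynes, and the absence of any base stronger than the acetylide should limit propargyl‑to‑allene isomerization of the new CH2 group.

Step 9
Reactants: 14 ortho‑alkynyl diarylpropene
Product: 15 8‑[4‑(benzyloxy)‑3‑methoxyphenyl]‑6‑[4‑(benzyloxy)‑3‑methoxybenzyl]‑2‑methoxy‑1‑(methoxymethoxy)‑7‑methylnaphthalene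
Conditions: [(tBu)2(2‑biphenylyl)P]Au(NCMe)SbF6 (5 mol %), CH2Cl2, rt
Reagents that add atoms: none
Why: The cationic monovalent gold centre π‑coordinates the C5≡C6 alkyne and the alkene carbon C7 attacks C6 anti to gold, which forms the C6–C7 bond and leaves a vinylgold at C5 and a cation at C8 that is doubly benzylic and stabilized by the para‑benzyloxy aryl group. Loss of the C7 proton aromatizes ring B and protodeauration of the C5–Au bond returns the catalyst, so the step is a redox‑neutral isomerization. The closest known reaction type is the gold‑ or platinum‑catalysed cycloaromatization of ortho‑alkynyl α‑substituted styrenes to naphthalenes. Ring B closes in the 6‑endo‑dig mode and no stereocentre is created, the propenyl geometry being erased when C7 loses its proton. The step needs 6‑endo closure in preference to 5‑exo attack at C5 and to attack by the pendant arenes, and the α‑aryl group secures this by making C7 the nucleophilic and C8 the cationic terminus, with only bonding to the distal carbon C6 leading to an aromatic ring. The MOM acetal, remote from the alkyne, and the benzyl ethers are spectators under these neutral aprotic conditions, and all four ring B substituents arrive in place.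

Step 10
Reactants: 15 MOM‑protected naphthalene
Product: 16 8‑[4‑(benzyloxy)‑3‑methoxyphenyl]‑6‑[4‑(benzyloxy)‑3‑methoxybenzyl]‑2‑methoxy‑7‑methylnaphthalen‑1‑ol
Conditions: conc. HCl (cat.), MeOH/THF, 50 °C, under argon
Reagents that add atoms: none
Why: Acid‑catalysed acetal exchange with methanol cleaves the aryl MOM ether as dimethoxymethane while aryl benzyl and methyl ethers are stable, and exclusion of air protects the electron‑rich naphthol.

Step 11
Reactants: 16 2‑methoxy‑1‑naphthol
Product: 17 8‑[4‑(benzyloxy)‑3‑methoxyphenyl]‑6‑[4‑(benzyloxy)‑3‑methoxybenzyl]‑2‑methoxy‑7‑methylnaphthalene‑1,4‑dione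
Conditions: K2NO(SO3)2, aq. KH2PO4, acetone, rt
Reagents that add atoms: potassium nitrosodisulfonate, [K+].[K+].[O]N(S(=O)(=O)[O-])S(=O)(=O)[O-]
Why: Teuber oxidation, in which one nitrosodisulfonate radical abstracts the phenolic hydrogen and a second adds at the free para position C4 before loss of imidodisulfonate gives the 1,4‑quinone; the ortho position is blocked by methoxy and the etherified guaiacol rings cannot be oxidized.

Step 12
Reactants: 17 bis(benzyl ether) naphthoquinone
Product: 19 larreantin, via naphthalene-1,4-diol 18 (not isolated)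
Conditions: H2 (1 atm), Pd/C, EtOAc/MeOH, rt; then air, rt
Reagents that add atoms: none
Why: Hydrogenolysis over palladium removes both aryl benzyl ethers and reduces the quinone to its hydroquinone, which should autoxidize back to the 2‑methoxy‑1,4‑naphthoquinone on exposure to air while the guaiacol phenols are air‑stable.

**Compound list**

1 | propiovanillone, 1‑(4‑hydroxy‑3‑methoxyphenyl)propan‑1‑one | CCC(=O)c1ccc(O)c(OC)c1 | starting material
2 | 1‑[4‑(benzyloxy)‑3‑methoxyphenyl]propan‑1‑one | CCC(=O)c1ccc(OCc2ccccc2)c(OC)c1 | intermediate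
3 | potassium (Z)‑1‑[4‑(benzyloxy)‑3‑methoxyphenyl]prop‑1‑en‑1‑olate, not isolated | C/C=C(\[O-])c1ccc(OCc2ccccc2)c(OC)c1.[K+] | intermediate
4 | (Z)‑1‑[4‑(benzyloxy)‑3‑methoxyphenyl]prop‑1‑en‑1‑yl trifluoromethanesulfonate | C/C=C(\OS(=O)(=O)C(F)(F)F)c1ccc(OCc2ccccc2)c(OC)c1 | intermediate
5 | (E)‑2‑{1‑[4‑(benzyloxy)‑3‑methoxyphenyl]prop‑1‑en‑1‑yl}‑4,4,5,5‑tetramethyl‑1,3,2‑dioxaborolane | C/C=C(\B1OC(C)(C)C(C)(C)O1)c1ccc(OCc2ccccc2)c(OC)c1 | intermediate
6 | 2‑bromoisovanillin, 2‑bromo‑3‑hydroxy‑4‑methoxybenzaldehyde | COc1ccc(C=O)c(Br)c1O | starting material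
7 | 2‑bromo‑4‑methoxy‑3‑(methoxymethoxy)benzaldehyde | COCOc1c(OC)ccc(C=O)c1Br | intermediate
8 | (Z)‑2‑{1‑[4‑(benzyloxy)‑3‑methoxyphenyl]prop‑1‑en‑1‑yl}‑4‑methoxy‑3‑(methoxymethoxy)benzaldehyde | COCOc1c(OC)ccc(C=O)c1/C(=C\C)c1ccc(OCc2ccccc2)c(OC)c1 | intermediate
9 | dimethyl (1‑diazo‑2‑oxopropyl)phosphonate | COP(=O)(OC)C(=[N+]=[N-])C(C)=O | starting material
10 | (Z)‑2‑{1‑[4‑(benzyloxy)‑3‑methoxyphenyl]prop‑1‑en‑1‑yl}‑1‑ethynyl‑4‑methoxy‑3‑(methoxymethoxy)benzene | COCOc1c(OC)ccc(C#C)c1/C(=C\C)c1ccc(OCc2ccccc2)c(OC)c1 | intermediate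
11 | [4‑(benzyloxy)‑3‑methoxyphenyl]methanol | COc1cc(CO)ccc1OCc1ccccc1 | starting material
12 | 1‑(benzyloxy)‑4‑(bromomethyl)‑2‑methoxybenzene | COc1cc(CBr)ccc1OCc1ccccc1 | intermediate
13 | alkynylmagnesium bromide of 10, not isolated | COCOc1c(OC)ccc(C#C[Mg]Br)c1/C(=C\C)c1ccc(OCc2ccccc2)c(OC)c1 | intermediate
14 | (Z)‑1‑{3‑[4‑(benzyloxy)‑3‑methoxyphenyl]prop‑1‑yn‑1‑yl}‑2‑{1‑[4‑(benzyloxy)‑3‑methoxyphenyl]prop‑1‑en‑1‑yl}‑4‑methoxy‑3‑(methoxymethoxy)benzene | COCOc1c(OC)ccc(C#CCc2ccc(OCc3ccccc3)c(OC)c2)c1/C(=C\C)c1ccc(OCc2ccccc2)c(OC)c1 | intermediate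
15 | 8‑[4‑(benzyloxy)‑3‑methoxyphenyl]‑6‑[4‑(benzyloxy)‑3‑methoxybenzyl]‑2‑methoxy‑1‑(methoxymethoxy)‑7‑methylnaphthalene | COCOc1c(OC)ccc2cc(Cc3ccc(OCc4ccccc4)c(OC)c3)c(C)c(-c3ccc(OCc4ccccc4)c(OC)c3)c12 | intermediate
16 | 8‑[4‑(benzyloxy)‑3‑methoxyphenyl]‑6‑[4‑(benzyloxy)‑3‑methoxybenzyl]‑2‑methoxy‑7‑methylnaphthalen‑1‑ol | COc1ccc2cc(Cc3ccc(OCc4ccccc4)c(OC)c3)c(C)c(-c3ccc(OCc4ccccc4)c(OC)c3)c2c1O | intermediate
17 | 8‑[4‑(benzyloxy)‑3‑methoxyphenyl]‑6‑[4‑(benzyloxy)‑3‑methoxybenzyl]‑2‑methoxy‑7‑methylnaphthalene‑1,4‑dione | COC1=CC(=O)c2cc(Cc3ccc(OCc4ccccc4)c(OC)c3)c(C)c(-c3ccc(OCc4ccccc4)c(OC)c3)c2C1=O | intermediate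
18 | 8‑(4‑hydroxy‑3‑methoxyphenyl)‑6‑(4‑hydroxy‑3‑methoxybenzyl)‑2‑methoxy‑7‑methylnaphthalene‑1,4‑diol, not isolated | COc1cc(O)c2cc(Cc3ccc(O)c(OC)c3)c(C)c(-c3ccc(O)c(OC)c3)c2c1O | intermediate
19 | larreantin, 8‑(4‑hydroxy‑3‑methoxyphenyl)‑6‑(4‑hydroxy‑3‑methoxybenzyl)‑2‑methoxy‑7‑methylnaphthalene‑1,4‑dione | COC1=CC(=O)c2cc(Cc3ccc(O)c(OC)c3)c(C)c(-c3ccc(O)c(OC)c3)c2C1=O | target

**Step count**

Total: 12 steps. Longest linear sequence: 10 steps (1, 2, 3, 5, 6, 8, 9, 10, 11, 12, from propiovanillone).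

**Steps most likely to fail, riskiest first**

Step 8. The newly formed CH2 is both benzylic and propargylic, so the acetylide could isomerize it to the allene. The electron‑rich benzyl bromide could also be lost to self‑benzylation or homocoupling before it is captured. The fallback replaces substitution by carbonyl addition and ionic deoxygenation. It sets out from alkyne 10, which is deprotonated with n‑BuLi in THF at −78 °C to the lithium acetylide F1. F1 is added to commercial 4‑(benzyloxy)‑3‑methoxybenzaldehyde (COc1cc(C=O)ccc1OCc1ccccc1) to give the racemic propargylic alcohol F2. Treatment of F2 with excess Et3SiH and CF3CO2H in CH2Cl2 at −40 °C should ionize the para‑alkoxybenzylic position and deliver hydride there. This returns to the route at enyne 14 without any basic step after the CH2 is formed.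

Step 9. Closure could go 5‑exo at C5, a pendant arene could add to the activated alkyne, or adventitious acid from the SbF6 salt could remove the MOM group or hydrate the alkyne. The fallback uses an iodonium electrophile in place of the π‑acid to make the same C6–C7 bond. It sets out from enyne 14, which with I2 and NaHCO3 in MeCN at rt should undergo 6‑endo iodocyclization and proton loss to the 5‑iodonaphthalene F3. Reductive deiodination of F3 with Pd(OAc)2, PPh3 and HCO2Na in DMF at 80 °C then returns to the route at naphthalene 15.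

Step 5. Transmetalation at the C–Br bond flanked by formyl and MOM‑oxy groups could be slow enough for protodeboronation of the α‑aryl alkenyl boronate to take over. The fallback reverses polarity and builds the alkene by carbonyl addition and dehydration. It sets out from bromide 7, which is masked as the dioxolane F4 with 1,2‑bis(trimethylsilyloxy)ethane and catalytic Me3SiOTf in CH2Cl2 at −78 °C. Bromine–lithium exchange with n‑BuLi in THF at −78 °C gives the aryllithium F5, which is added to ketone 2 premixed with LaCl3·2LiCl to suppress enolization, giving the racemic tertiary carbinol F6. Catalytic TsOH·H2O in wet acetone should dehydrate F6 through the diaryl cation and hydrolyse the dioxolane while sparing the aryl MOM ether. This returns to the route at aldehyde 8, accompanied by the E isomer F7, which is removed by chromatography (it would in any case converge in step 9).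

**Further compounds**

F1 | step 8 | lithium acetylide of 10 (not isolated) | [Li]C#Cc1ccc(OC)c(OCOC)c1/C(=C\C)c1ccc(OCc2ccccc2)c(OC)c1
F2 | step 8 | racemic 1‑[4‑(benzyloxy)‑3‑methoxyphenyl]‑3‑aryl‑prop‑2‑yn‑1‑ol (aryl = ring A of 10, Z propenyl retained) | COCOc1c(OC)ccc(C#CC(O)c2ccc(OCc3ccccc3)c(OC)c2)c1/C(=C\C)c1ccc(OCc2ccccc2)c(OC)c1
F3 | step 9 | 8‑[4‑(benzyloxy)‑3‑methoxyphenyl]‑6‑[4‑(benzyloxy)‑3‑methoxybenzyl]‑5‑iodo‑2‑methoxy‑1‑(methoxymethoxy)‑7‑methylnaphthalene | COCOc1c(OC)ccc2c(I)c(Cc3ccc(OCc4ccccc4)c(OC)c3)c(C)c(-c3ccc(OCc4ccccc4)c(OC)c3)c12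
F4 | step 5 | 2‑[2‑bromo‑4‑methoxy‑3‑(methoxymethoxy)phenyl]‑1,3‑dioxolane | COCOc1c(OC)ccc(C2OCCO2)c1Br
F5 | step 5 | [2‑(1,3‑dioxolan‑2‑yl)‑5‑methoxy‑6‑(methoxymethoxy)phenyl]lithium (not isolated) | [Li]c1c(OCOC)c(OC)ccc1C1OCCO1
F6 | step 5 | racemic 1‑[4‑(benzyloxy)‑3‑methoxyphenyl]‑1‑[2‑(1,3‑dioxolan‑2‑yl)‑5‑methoxy‑6‑(methoxymethoxy)phenyl]propan‑1‑ol | CCC(O)(c1ccc(OCc2ccccc2)c(OC)c1)c1c(OCOC)c(OC)ccc1C1OCCO1
F7 | step 5 | (E)‑2‑{1‑[4‑(benzyloxy)‑3‑methoxyphenyl]prop‑1‑en‑1‑yl}‑4‑methoxy‑3‑(methoxymethoxy)benzaldehyde | COCOc1c(OC)ccc(C=O)c1/C(=C/C)c1ccc(OCc2ccccc2)c(OC)c1
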